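The route rests on cutting two bonds that end on the same aryl group (later the two 5,7-dimethoxycoumarin-8-yl units): C1–aryl and C7–aryl, where C1 and C7 are the β-carbon and the acyl carbon of a 4,6,6-trimethylcyclohexa-1,3-diene-1-carboxylate that becomes the cyclohexene ring. One aryllithium, used twice in a single flask, adds in conjugate fashion at C1 under a chiral diether and then captures at C7 the ketene shed by the hindered aryl ester enolate, which should give the trans diaryl ketone with C1 and C6 set. The precursor is the 2,6-di-tert-butyl-4-methoxyphenyl dienoate from isophorone; both coumarin pyranone rings are annulated afterwards, and C7=O is reduced last.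

Key step: step 8

Locants: target numbering is used from step 8 on: C1 (ring CH bearing aryl), C2=C3 (C3 methyl), C4 (CH2), C5 (CMe2), C6 (ring CH bearing C7), C7 (exocyclic carbon).

Assumption: (R,R)-1,2-dimethoxy-1,2-diphenylethane is taken to steer the aryl group to the Si face of the β-carbon (giving 1S); if the sense is the opposite, the (S,S)-ligand is used and nothing else changes.

Step 1
Reactants: 1 isophorone (3,5,5-trimethylcyclohex-2-en-1-one)
Product: 2 6-(hydroxymethylidene)-3,5,5-trimethylcyclohex-2-en-1-one
Conditions: NaH, HCO2Et, cat. EtOH, THF, 0 °C to rt; aq. HCl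
Reagents that add atoms: ethyl formate, CCOC=O
Why: Crossed Claisen formylation under equilibrating conditions should end at the α′-methylene between C=O and CMe2, because only that product is drained as a chelated β-keto aldehyde enolate, as is usual for cyclic enones.

Step 2
Reactants: 2 6-(hydroxymethylidene)-3,5,5-trimethylcyclohex-2-en-1-one
Product: 3 6-(isopropoxymethylidene)-3,5,5-trimethylcyclohex-2-en-1-one (enol ether geometry not assigned and without consequence)
Conditions: K2CO3, i-PrI, acetone, reflux
Reagents that add atoms: 2-iodopropane, CC(C)I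
Why: Williamson-type O-alkylation of the β-keto aldehyde enolate with a secondary iodide goes to the aldehyde-derived oxygen and gives the alkoxymethylene ketone.

Step 3
Reactants: 3 6-(isopropoxymethylidene)-3,5,5-trimethylcyclohex-2-en-1-one
Product: 5 4,6,6-trimethylcyclohexa-1,3-diene-1-carbaldehyde, via allylic alcohol 4 (not isolated)
Conditions: NaBH4, CeCl3·7H2O, MeOH, 0 °C; then 1 M HCl, THF, rt
Reagents that add atoms: water, O
Why: Luche 1,2-reduction followed by acid ionisation of the allylic alcohol and hydrolysis of the oxocarbenium ion (reductive 1,3-carbonyl transposition) should leave the conjugated dienal with the formyl carbon next to CMe2.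

Step 4
Reactants: 5 4,6,6-trimethylcyclohexa-1,3-diene-1-carbaldehyde
Product: 6 4,6,6-trimethylcyclohexa-1,3-diene-1-carboxylic acid
Conditions: NaClO2, NaH2PO4, 2-methyl-2-butene, t-BuOH/H2O, rt
Reagents that add atoms: sodium chlorite, [Na+].[O-]Cl=O
Why: Pinnick oxidation converts unsaturated aldehydes to acids without touching the diene, since the scavenger removes the hypochlorous acid.

Step 5
Reactants: 6 4,6,6-trimethylcyclohexa-1,3-diene-1-carboxylic acid; 7 2,6-di-tert-butyl-4-methoxyphenol
Product: 9 2,6-di-tert-butyl-4-methoxyphenyl 4,6,6-trimethylcyclohexa-1,3-diene-1-carboxylate, via acid chloride 8 (not isolated)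
Conditions: (COCl)2, cat. DMF, CH2Cl2, 0 °C to rt, concentrate; then 7, n-BuLi, THF, 0 °C to rt
Reagents that add atoms: none
Why: Acylation of the lithium phenoxide by the acid chloride is the standard entry to esters of 2,6-di-tert-butylphenols, and the blocked para position leaves only O-acylation.

Step 6
Reactants: 10 3,5-dimethoxyphenol
Product: 11 1,3-dimethoxy-5-(methoxymethoxy)benzene
Conditions: NaH, MOMCl, THF/DMF, 0 °C to rt
Reagents that add atoms: chloromethyl methyl ether, COCCl
Why: Williamson-type O-alkylation of the phenoxide installs the acetal that later directs lithiation and is removable without touching the methyl ethers.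

Step 7
Reactants: 11 1,3-dimethoxy-5-(methoxymethoxy)benzene
Product: 12 2-(methoxymethoxy)-4,6-dimethoxyphenyllithium (salt-free solution, diluted with toluene, titrated and used at once)
Conditions: n-BuLi (hexanes), Et2O, 0 °C to rt; dilute with toluene
Reagents that add atoms: n-butyllithium, [Li]CCCC
Why: Directed ortho-metalation should occur at the carbon between the acetal and a methoxy group, since the chelating acetal is the stronger director in a weakly coordinating solvent; leaving out THF, amines and lithium halides keeps the chiral diether of step 8 the only strong external donor.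

Step 8
Reactants: 9 2,6-di-tert-butyl-4-methoxyphenyl 4,6,6-trimethylcyclohexa-1,3-diene-1-carboxylate; 12 2-(methoxymethoxy)-4,6-dimethoxyphenyllithium (3 equiv, two are consumed)
Product: 17 [2-(methoxymethoxy)-4,6-dimethoxyphenyl][(1R,2S)-2-[2-(methoxymethoxy)-4,6-dimethoxyphenyl]-4,6,6-trimethylcyclohex-3-en-1-yl]methanone (trans ketone; 1S,6R in target locants), via lithium ester enolate 13 (not isolated), via ketene 14 (not isolated), via lithium ketone enolate 15 (not isolated), via cis ketone 16 (not isolated)
Conditions: (R,R)-1,2-dimethoxy-1,2-diphenylethane (3.3 equiv), toluene/Et2O, −78 °C; warm to 0 °C; MeOH, then NaOMe, MeOH, 50 °C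
Reagents that add atoms: none
Why: Proposed new method: the ligand-bound aryllithium should add 1,4 to the dienoate at the β-carbon (C1), the α,α-disubstituted ester enolate 13 should expel lithium 2,6-di-tert-butyl-4-methoxyphenoxide on warming to give ketene 14, and a second aryllithium should take the sp carbon (C7) to give ketone enolate 15. The closest known reaction types are the chiral-diether-mediated conjugate addition of aryllithiums to hindered aryl enoates and the collapse of hindered aryl ester enolates to ketenes with capture by organolithiums; joining them in one flask with one reagent is the untested part. No ring is closed, so no mode of closure applies. C1 is set by the chiral diether–lithium complex, expected to deliver the aryl group to the Si face of the β-carbon, and C6 is set by protonation followed by methoxide equilibration, which should turn the expected kinetic cis epimer 16 into the trans ketone with both large groups pseudo-equatorial. The step needs 1,4-addition over 1,2- and 1,6-addition and over deprotonation at C4 or the C3 methyl; the ester bulk, the fully substituted C3 and the low basicity of the chelated, doubly ortho-oxygenated aryllithium in toluene at −78 °C should secure this.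

Step 9
Reactants: 17 trans ketone
Product: 18 (2-hydroxy-4,6-dimethoxyphenyl)[(1R,2S)-2-(2-hydroxy-4,6-dimethoxyphenyl)-4,6,6-trimethylcyclohex-3-en-1-yl]methanone
Conditions: HCl (1 M in MeOH), rt to 40 °C
Reagents that add atoms: none
Why: Acid-catalysed acetal methanolysis should free both phenols, and dilute acid at low temperature is chosen so that the ring alkene is not protonated and neither phenol cyclises onto C3 or C7.

Step 10
Reactants: 18 bisphenol ketone
Product: 20 3-[(1S,6R)-6-(3-formyl-2-hydroxy-4,6-dimethoxybenzoyl)-3,5,5-trimethylcyclohex-2-en-1-yl]-2-hydroxy-4,6-dimethoxybenzaldehyde, via bis(hydroxymethyl) bisphenol 19 (not isolated)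
Conditions: MgCl2, Et3N, (CH2O)n, MeCN, reflux; aq. HCl
Reagents that add atoms: formaldehyde (from paraformaldehyde), C=O
Why: Magnesium-mediated ortho-formylation: each chloromagnesium phenoxide (ArOMgCl) should deliver formaldehyde to its single free ortho carbon and the hydroxymethyl group is then oxidised by hydride transfer to more formaldehyde, so the carbon para to oxygen is not attacked.

Step 11
Reactants: 20 dialdehyde
Product: 22 8-[(1S,6R)-6-(5,7-dimethoxy-2-oxo-2H-chromene-8-carbonyl)-3,5,5-trimethylcyclohex-2-en-1-yl]-5,7-dimethoxy-2H-chromen-2-one, via bis(hydroxycinnamate) diester 21 (not isolated)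
Conditions: Ph3P=CHCO2Et, PhNEt2, reflux
Reagents that add atoms: ethyl (triphenylphosphoranylidene)acetate, CCOC(=O)C=P(c1ccccc1)(c1ccccc1)c1ccccc1
Why: Wittig olefination of each salicylaldehyde followed by thermal E-to-Z isomerisation and lactonisation is the standard route from 2-hydroxy-4,6-dimethoxybenzaldehydes to 5,7-dimethoxycoumarins, and the hindered ketone is inert to the stabilised ylide.

Step 12
Reactants: 22 bis-coumarin ketone
Product: 23 8-[(1S,6R)-6-[(R)-(5,7-dimethoxy-2-oxo-2H-chromen-8-yl)(hydroxy)methyl]-3,5,5-trimethylcyclohex-2-en-1-yl]-5,7-dimethoxy-2H-chromen-2-one (IN0553)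
Conditions: NaBH4, CeCl3·7H2O, MeOH/THF, −20 to 0 °C
Reagents that add atoms: none
Why: Borohydride reduction under Felkin–Anh control, with hydride approaching anti to the quaternary C5 and past H-6, should give the (R)-carbinol at C7, while Luche-type conditions spare the two lactones and their conjugated C=C bonds; the ketone is reduced last because the electron-rich benzylic alcohol would not survive acid or free ortho-phenols.

Compound list
1 | isophorone | CC1=CC(=O)CC(C)(C)C1 | starting material
2 | 6-(hydroxymethylidene)-3,5,5-trimethylcyclohex-2-en-1-one | CC1=CC(=O)C(=CO)C(C)(C)C1 | intermediate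
3 | 6-(isopropoxymethylidene)-3,5,5-trimethylcyclohex-2-en-1-one | CC1=CC(=O)C(=COC(C)C)C(C)(C)C1 | intermediate
4 | 6-(isopropoxymethylidene)-3,5,5-trimethylcyclohex-2-en-1-ol (racemic, not isolated) | CC1=CC(O)C(=COC(C)C)C(C)(C)C1 | intermediate
5 | 4,6,6-trimethylcyclohexa-1,3-diene-1-carbaldehyde | CC1=CC=C(C=O)C(C)(C)C1 | intermediate
6 | 4,6,6-trimethylcyclohexa-1,3-diene-1-carboxylic acid | CC1=CC=C(C(=O)O)C(C)(C)C1 | intermediate
7 | 2,6-di-tert-butyl-4-methoxyphenol | COc1cc(C(C)(C)C)c(O)c(C(C)(C)C)c1 | starting material
8 | 4,6,6-trimethylcyclohexa-1,3-diene-1-carbonyl chloride (not isolated) | CC1=CC=C(C(=O)Cl)C(C)(C)C1 | intermediate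
9 | 2,6-di-tert-butyl-4-methoxyphenyl 4,6,6-trimethylcyclohexa-1,3-diene-1-carboxylate | COc1cc(C(C)(C)C)c(OC(=O)C2=CC=C(C)CC2(C)C)c(C(C)(C)C)c1 | intermediate
10 | 3,5-dimethoxyphenol | COc1cc(O)cc(OC)c1 | starting material
11 | 1,3-dimethoxy-5-(methoxymethoxy)benzene | COCOc1cc(OC)cc(OC)c1 | intermediate
12 | 2-(methoxymethoxy)-4,6-dimethoxyphenyllithium | [Li]c1c(OC)cc(OC)cc1OCOC | intermediate
13 | lithium enolate of the 2,6-di-tert-butyl-4-methoxyphenyl 2-aryl-4,6,6-trimethylcyclohex-3-ene-1-carboxylate, aryl-bearing carbon arranged as in 17 (not isolated) | COCOc1cc(OC)cc(OC)c1[C@H]1C=C(C)CC(C)(C)C1=C(O[Li])Oc1c(C(C)(C)C)cc(OC)cc1C(C)(C)C | intermediate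
14 | [6-[2-(methoxymethoxy)-4,6-dimethoxyphenyl]-2,2,4-trimethylcyclohex-4-en-1-ylidene]methanone, ketene, aryl-bearing carbon arranged as in 17 (not isolated) | COCOc1cc(OC)cc(OC)c1[C@H]1C=C(C)CC(C)(C)C1=C=O | intermediate
15 | lithium C6=C7 enolate of ketone 17 (not isolated) | COCOc1cc(OC)cc(OC)c1[C@H]1C=C(C)CC(C)(C)C1=C(O[Li])c1c(OC)cc(OC)cc1OCOC | intermediate
16 | [2-(methoxymethoxy)-4,6-dimethoxyphenyl][(1S,2S)-2-[2-(methoxymethoxy)-4,6-dimethoxyphenyl]-4,6,6-trimethylcyclohex-3-en-1-yl]methanone, cis C6 epimer (not isolated) | COCOc1cc(OC)cc(OC)c1[C@H]1C=C(C)CC(C)(C)[C@H]1C(=O)c1c(OC)cc(OC)cc1OCOC | intermediate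
17 | [2-(methoxymethoxy)-4,6-dimethoxyphenyl][(1R,2S)-2-[2-(methoxymethoxy)-4,6-dimethoxyphenyl]-4,6,6-trimethylcyclohex-3-en-1-yl]methanone, trans | COCOc1cc(OC)cc(OC)c1[C@H]1C=C(C)CC(C)(C)[C@@H]1C(=O)c1c(OC)cc(OC)cc1OCOC | intermediate
18 | (2-hydroxy-4,6-dimethoxyphenyl)[(1R,2S)-2-(2-hydroxy-4,6-dimethoxyphenyl)-4,6,6-trimethylcyclohex-3-en-1-yl]methanone | Oc1cc(OC)cc(OC)c1[C@H]1C=C(C)CC(C)(C)[C@@H]1C(=O)c1c(OC)cc(OC)cc1O | intermediate
19 | [2-hydroxy-3-(hydroxymethyl)-4,6-dimethoxyphenyl][(1R,2S)-2-[2-hydroxy-3-(hydroxymethyl)-4,6-dimethoxyphenyl]-4,6,6-trimethylcyclohex-3-en-1-yl]methanone (not isolated) | Oc1c(CO)c(OC)cc(OC)c1[C@H]1C=C(C)CC(C)(C)[C@@H]1C(=O)c1c(OC)cc(OC)c(CO)c1O | intermediate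
20 | 3-[(1S,6R)-6-(3-formyl-2-hydroxy-4,6-dimethoxybenzoyl)-3,5,5-trimethylcyclohex-2-en-1-yl]-2-hydroxy-4,6-dimethoxybenzaldehyde | Oc1c(C=O)c(OC)cc(OC)c1[C@H]1C=C(C)CC(C)(C)[C@@H]1C(=O)c1c(OC)cc(OC)c(C=O)c1O | intermediate
21 | diethyl bis[(E)-2-hydroxycinnamate] from 20, each formyl group replaced by (E)-CH=CH-CO2Et (not isolated) | Oc1c(/C=C/C(=O)OCC)c(OC)cc(OC)c1[C@H]1C=C(C)CC(C)(C)[C@@H]1C(=O)c1c(OC)cc(OC)c(/C=C/C(=O)OCC)c1O | intermediate
22 | 8-[(1S,6R)-6-(5,7-dimethoxy-2-oxo-2H-chromene-8-carbonyl)-3,5,5-trimethylcyclohex-2-en-1-yl]-5,7-dimethoxy-2H-chromen-2-one | COc1cc(OC)c2ccc(=O)oc2c1[C@H]1C=C(C)CC(C)(C)[C@@H]1C(=O)c1c(OC)cc(OC)c2ccc(=O)oc12 | intermediate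
23 | 8-[(1S,6R)-6-[(R)-(5,7-dimethoxy-2-oxo-2H-chromen-8-yl)(hydroxy)methyl]-3,5,5-trimethylcyclohex-2-en-1-yl]-5,7-dimethoxy-2H-chromen-2-one (IN0553) | COc1cc(OC)c2ccc(=O)oc2c1[C@H]1C=C(C)CC(C)(C)[C@@H]1[C@@H](O)c1c(OC)cc(OC)c2ccc(=O)oc12 | target

Total step count: 12. Longest linear sequence: 10 steps (steps 1–5, then 8–12); the aryl branch (steps 6–7) joins at step 8.

Steps most likely to fail

Step 8. The aryllithium may act as a base at C4 or the C3 methyl instead of adding. Its internal chelation may override the chiral diether and erode enantioselectivity. The relay from ester enolate to ketene to ketone enolate may stall or consume the ketene unproductively, and equilibration at C6 may not favour trans.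

Step 12. Hydride delivery to a carbonyl flanked by two ortho substituents and a hindered CH may be slow, facial selectivity at C7 may be poor or reversed, and the lactones may be attacked. The fallback goes from 22 directly to 23 with no new compound (F0). It is a catalyst-controlled reduction with a 2-methyl-CBS-oxazaborolidine and catecholborane in toluene at −78 to −40 °C, in which the oxazaborolidine activates the ketone and its chirality, not C6, selects the face. The catalyst antipode that gives the (7R) carbinol is found by running both.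

Step 10. The phenol hydrogen-bonded to the C7 ketone is deactivated and may be formylated slowly or incompletely, and magnesium enolisation of the ketone may lead to hydroxymethylation at C6. The fallback sets out from 18 and returns at 22, bypassing steps 10 and 11. Both phenols are esterified with propiolic acid (DCC, CH2Cl2, 0 °C) to give the bis(aryl propiolate) F1. PtCl4 in dioxane/1,2-dichloroethane (or Ph3PAuCl with AgSbF6) then induces intramolecular hydroarylation of each alkyne by the one free ortho carbon of its electron-rich ring, closing both pyranone rings.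

Further compounds
F1 | step 10 | 2-[(1S,6R)-6-[2,4-dimethoxy-6-(propioloyloxy)benzoyl]-3,5,5-trimethylcyclohex-2-en-1-yl]-3,5-dimethoxyphenyl propiolate | C#CC(=O)Oc1cc(OC)cc(OC)c1[C@H]1C=C(C)CC(C)(C)[C@@H]1C(=O)c1c(OC)cc(OC)cc1OC(=O)C#C
F0 | step 12 | none | none
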